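The numbers in the tables were generated by integration for an exercise; the scatter is artificial.

In a one-step world every D that reacts reappears as X and takes one G with it, while the slope of ln c(D) keeps step with free G.

in all of them: D 0.30 M

| run | G | J | remark | time |
|---|---|---|---|---|
| winter | 3 equiv | 1.5 equiv | the very flask that is asked about, followed so far |  |
| spring | 2 equiv | 1.5 equiv | run made earlier |  |
| flask | 3.00 equiv | 1.50 equiv |  | 2.0 h |

- winter (time / min: D / %, X / %): 10.0: 69, 31; 20.0: 50, 50; 30.0: 38, 60; 40.0: 29, 70; 50.0: 26, 72
- spring (time / min: D / %, X / %): 8.00: 82, 18; 20.0: 61, 37; 40.0: 46, 55; 60.0: 33, 60; 80.0: 26, 62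

(scatter of a reading: 1.5 percentage points)

- the earlier runs do not show how much of G is bound; that part of a forecast is a guess

- part of the D that has reacted at 2.0 h
- share of the unused G that is free and not bound as Z, at 2.0 h

I keep the books on D, the limiting reagent, in the winter run, which is the asked flask followed so far. At 50.0 min the entries are 26 % of D left and 72 % as X, a gap of 2 percentage points, within the scatter; the spring run at 80.0 min shows a gap of 12 points, so a further entry opens late.

Next comes G. With G in excess, D decays pseudo-first-order. The first winter reading gives a slope of 0.0371 min⁻¹ and the first spring reading 0.0248 min⁻¹, a ratio of 0.668 against a charge ratio of 0.667, so I take the slope as a measure of free G. Between 20.0 min and 50.0 min the winter slope is 0.0218 min⁻¹; letting the first slope stand for the full charge, I estimate free G at 58.7 % of its charge. The reaction with D has by then left 79.3 % unused. I treat the binding as settled, and the difference is the bound share, G unused yet not free, as a part of the G charged: 20.6 %.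

Carrying the late slope on to 2.0 h leaves 5.65 % of D, so 94.3 % has reacted. Then 68.6 % of G is unused, and holding the bound share leaves 70.0 % of that free.

The forecast differs from my reckoning, with 91 % reacted and 75 % free, and says of the second, "Free G share is a guess".

The flask gives 94.6 % reacted and 68.2 % free.

    D + G → L + X (k = 0.0479 L mol⁻¹ min⁻¹)
    G + L ⇌ Z, settled at all times (K = 51.0 L mol⁻¹)
    L + J ⇌ Q (K = 4.50 L mol⁻¹, k = 6.93 L mol⁻¹ min⁻¹)
    L + X → E (k = 0.330 L mol⁻¹ min⁻¹)

At 2.00 h the flask holds 0.196 M of Z, which is 21.7 % of the G charged, against my bound share of 20.6 %. The same reckoning goes to a neighbour charged with 0.750 equiv of G, everything else as in the flask. With 42.8 % of its D reacted at 2.0 h, one G gone for each D leaves 42.9 % of its G unused. Holding my bound share at 20.6 % of the G charged, I reckon 52.0 % of that unused G free, and that neighbour gives 54.0 %.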